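In the first seconds of every flask the enzyme meets the impurity, so I set the zero of my scale where the enzyme charge equals the impurity charge.

| setting | gamma | alpha | epsilon |
|---|---|---|---|
| substrate | 0.035 M | 0.035 M | 0.035 M |
| enzyme | 0.40 µM | 1.2 µM | 4.0 µM |
| impurity | 0.74 µM | 0.74 µM | 0.74 µM |
| time | 25 min | 25 min | 25 min |

    substrate + enzyme → target + enzyme, rate k1*[substrate]*[enzyme]/(1 + ([substrate]/Km1) + ([target]/Kp1)) (Km1 = 29 mM, Kp1 = 0.74 mM, k1 = 98000 M⁻¹ s⁻¹)
    enzyme + impurity → spent catalyst A (k2 = 1.6 × 10⁵ M⁻¹ s⁻¹)
    enzyme → spent catalyst B (k3 = 0.082 min⁻¹)

- amount of target at the end, in percent of the substrate charged for gamma, alpha, epsilon, in this order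
- how the row runs (rises all the way / rises, then falls / falls all the way / falls, then rises / hardly changes)

- "hardly changes" means that all values lie within two and a half points (for a concentration: within two and a half percent of the largest)
- run time (gamma): 25 min

I drew target against time for alpha.

1. The titration. The enzyme's life against the impurity at its charged level, 8.45 s, is far shorter than the enzyme's decay time, 12.2 min, so I let the impurity, the limiting reagent of that step in alpha, take its equal of enzyme at once. That leaves an excess of 0.460 µM.

2. The start. With that excess, target rises at 1.23 min⁻¹ as a fraction of the charge.

3. The knee. Near 4.67 % of the charge, the target term in the denominator equals the rest of it, and product inhibition bends the curve.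

4. The dose. I integrated the rate law with x the target fraction and u the substrate fraction left: −A·ln u − B·x equals the rate constant times the time integral of [enzyme], with A = 48.3 and B = 46.1. For a decaying excess the right side is 28.7, and I call it the working dose: the excess times the rate constant times the decay's integral up to the end.

5. The end point. Starting from x = 0.7 and repeating, I got 71.7 %, 72.2 %, then 72.3 % for alpha.

6. The level. With time removed, the dose becomes 33.0, and alpha's curve runs toward about 75.2 %.

Gamma's enzyme charge lies below the zero, so my dose stopped short of gamma.

The forecast gave 9.8 %, 72.4 % and 99.4 %, a row that rises all the way, on the ground that “only the excess survives, then decays”. My own alpha figure stood at 72.3 % when I stopped repeating.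

The flasks gave 9.80 %, 72.4 % and 99.4 %, a row that rises all the way. At 25.0 min, alpha still held 4.84 % of its catalyst as enzyme, beside 27.6 % of its substrate. The dose alpha had not yet spent, 4.25, goes with the rise to 75.4 % target at 250 min. For epsilon, the excess of 3.26 µM gives a dose of 204, and with x set to 1 the rule leaves 0.568 % of the substrate. Epsilon held 0.57 % of its substrate at 25.0 min.

The constants used here were set for the occasion; the result is computed.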